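The runs are calculated for substances that don't exist.

The easy step first: at the bench I expect a charge of substrate, stirred under a held gas phase, to give the same percent of target at the same time, whatever the size of the charge.

| setting | elm | ash | flask |
|---|---|---|---|
| substrate | 0.75 M | 3 M | 1.5 M |
| gas phase | 200 mM (held) | 200 mM (held) | 200 mM (held) |
| remark | run made earlier | run made earlier |  |
| time |  |  | 3.0 h |

| run | time / h | target / % |
|---|---|---|
| elm | 0.417 | 2.2 |
| elm | 1.33 | 6.3 |
| elm | 2.50 | 11.6 |
| elm | 4.00 | 14.1 |
| ash | 0.833 | 1.8 |
| ash | 2.00 | 3.9 |
| ash | 2.50 | 5.9 |
| ash | 4.00 | 4.4 |

(standard deviation of a reading: 1 percentage point)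

- at the start none of the gas phase is in solution

- north-west: doubling the transfer coefficient of the gas phase, all else as stated
- west: doubling the saturation concentration of gas phase, all else as stated

1. amount of target at 3.0 h, in percent of the substrate charged
2. the change that raises the amount of target at 3.0 h, in percent of the substrate charged most ("none" if none brings more than 2 percentage points) (north-west / west / none)
3. amount of target at 3.0 h, in percent of the substrate charged, after north-west

Both earlier runs were read at 2.50 h under the gas phase of the flask, so the habit can be tried. The elm run, at 0.75 M, stands at 11.6 % then, and the ash run, with 4.00 times that charge, should stand there too, but it reads 5.9 %. The ratio of the two percentages is 1.97 where the habit wants 1, and the gap of 5.7 percentage points stands against a scatter of 1 point, so the habit stops working between these charges.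

I replace it with a reading of 1.40, my charge penalty: the factor by which the percent of target at a fixed time falls for each doubling of the charge. In the trade this is an apparent order in substrate, here near 0.515. The flask lies one doubling above the elm run, so I reckon 8.29 % for it at 2.50 h. The ash run reads 1.5 points lower at 4.00 h, about the scatter of 1.4 points on a difference of two readings, so I read no fall from it. A straight line between the last two elm readings gives 12.4 % at 3.0 h, and if the penalty holds at that time as well, I reckon 8.86 % for the flask.

The penalty says nothing about the gas, and the forecast, which gives 9 %, a little above my figure, with west as the best change and 14 % after north-west, rests on the view that “gas transfer and reaction act in series”.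

The flask gives 8.32 % at 3.0 h, and west is the best change, gaining 4.5 points against 2.1 points for north-west, which leaves 10.5 %. The scheme is:

    dissolved gas + target → over-reacted product (k = 0.372 L mol⁻¹ h⁻¹)
    2 substrate → homo dimer (k = 0.432 L mol⁻¹ h⁻¹)
    dissolved gas + target → over-reaction product (k = 0.466 L mol⁻¹ h⁻¹)
    substrate + dissolved gas → target (k = 0.948 L mol⁻¹ h⁻¹)
    gas phase ⇌ dissolved gas, rate k5*(csat - [dissolved gas]) (kL = 1.19 h⁻¹)

At 3.00 h the flask holds homo dimer at 73.7 %, more than its target. The neighbour flask charged with 0.38 M and read at the same time lies 1.98 doublings below this flask, so the penalty lifts 8.32 % to 16.3 %, and that neighbour flask holds 17.2 %.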